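The plan rests on cutting the C4–C4a bond of the pyranone ring. On the benzene ring the ether oxygen O1 (on C8a) and the prenyl group (on C6) lie para to each other. In the ring-opened aryl ether the future C4a and C8 are therefore interchangeable ortho positions. One intramolecular Friedel–Crafts acylation closes the heterocycle, puts prenyl at C6 without a regiochemical choice, and leaves C8 as the only free ring carbon for the hexanoate arm. Its precursor is a (2S,3R)-3-aryloxy-2-methylbutanoic acid that already holds both methyl-bearing stereocentres (Fráter–Seebach methylation, Mitsunobu inversion) and carries silyl ethers on the two oxygens beside prenyl. C1′ is set last on an ortho-quinone methide.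

Key step: step 7

Numbering: chroman-4-one numbering is used (O1, C2, C3, C4, C4a, C5–C8, C8a). C1′ is the benzylic carbon of the side chain (C3 of the hexanoate). The target is the cis-(2R,3S)-2,3-dimethylchromanone with R configuration at C1′.

Design choices:
- **Free para phenol.** The phenol oxygen para to prenyl is the least hindered of the three and would be silylated first. It cannot be left free by partial silylation, so all three are silylated and the exposed one is released (steps 3 and 4).
- **Ester.** The ester is tert-butyl, so the acid is freed without hydroxide or heat. Phenolic silyl ethers and β-aryloxy esters tolerate neither well.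
- **Proton trap.** The acylation releases HCl, which together with SnCl4 is a strong proton source towards a trisubstituted alkene. A hindered pyridine that does not bind SnCl4 is added to take it up.
- **Base exposure.** The cis-chromanone is the less stable C3 epimer, so nothing stronger than bicarbonate, and no stoichiometric amine, is used after ring closure.

The squaramide in step 10 is chosen to direct the enolate to the Si face of C1′. A trial of the quinidine- and quinine-derived pseudo-enantiomers under the same conditions shows which one does so.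

Step 1
Reactants: 1 tert-butyl (S)-3-hydroxybutanoate
Product: 3 tert-butyl (2S,3S)-3-hydroxy-2-methylbutanoate, via dilithium alkoxide enolate 2 (not isolated)
Conditions: LiN(iPr)2 (2.2 equiv), THF, −78 → −20 °C; MeI (1.5 equiv), DMPU, −78 → −20 °C; AcOH quench
Reagents that add atoms: methyl iodide, CI
Why: Fráter–Seebach alkylation: the second equivalent of base gives the lithium-chelated alkoxide enolate 2, whose six-membered chelate is methylated on the face away from the C3 methyl group, so the new C2 centre is set S (anti to the resident 3S carbinol) by 1,2-induction.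

Step 2
Reactants: 4 phloroglucinol; 5 prenyl bromide
Product: 6 2-(3-methylbut-2-enyl)benzene-1,3,5-triol
Conditions: 4 (3 equiv), KOH (1 equiv per 5), H2O, 0 °C → rt
Reagents that add atoms: none
Why: C-alkylation of an ambident phenolate: in water the oxygen atoms of the phloroglucinolate are solvated, so the soft allylic bromide is taken up at ring carbon by SN2 attack at its primary end, and the excess of 4 holds back a second prenylation.

Step 3
Reactants: 6 2-(3-methylbut-2-enyl)benzene-1,3,5-triol
Product: 7 1,3,5-tris(tert-butyldimethylsilyloxy)-2-(3-methylbut-2-enyl)benzene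
Conditions: TBSCl (3.6 equiv), imidazole (7 equiv), DMF, rt
Reagents that add atoms: tert-butyldimethylsilyl chloride, CC(C)(C)[Si](C)(C)Cl
Why: Standard imidazole-promoted O-silylation under acid-free conditions, which caps all three phenols (the two beside prenyl included) before the prenylphenol can oxidise or cyclise.

Step 4
Reactants: 7 1,3,5-tris(tert-butyldimethylsilyloxy)-2-(3-methylbut-2-enyl)benzene
Product: 8 3,5-bis(tert-butyldimethylsilyloxy)-4-(3-methylbut-2-enyl)phenol
Conditions: Bu4NF (1.0 equiv), AcOH (1.0 equiv), THF, −40 → −10 °C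
Reagents that add atoms: none
Why: Sterically differentiated fluoride desilylation: the silyl ether para to prenyl is flanked by two ring hydrogens whereas the other two are buttressed by the prenyl methylene, so one equivalent of buffered fluoride in the cold should free the exposed oxygen first, and material cleaved elsewhere or twice is returned to 7 under the conditions of step 3.

Step 5
Reactants: 8 3,5-bis(tert-butyldimethylsilyloxy)-4-(3-methylbut-2-enyl)phenol; 3 tert-butyl (2S,3S)-3-hydroxy-2-methylbutanoate
Product: 9 tert-butyl (2S,3R)-3-[3,5-bis(tert-butyldimethylsilyloxy)-4-(3-methylbut-2-enyl)phenoxy]-2-methylbutanoate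
Conditions: PPh3 (1.5 equiv), DIAD (1.5 equiv, slow addition), toluene, 0 °C → rt
Reagents that add atoms: none
Why: Mitsunobu etherification: the phenoxide of 8, unhindered at both ortho positions, displaces the oxyphosphonium group of 3 by SN2 with inversion, turning 3S into 3R and hence the anti into the syn array while C2 is untouched, and the non-polar solvent, slow azodicarboxylate addition and bulky ester disfavour competing elimination.

Step 6
Reactants: 9 tert-butyl (2S,3R)-3-[3,5-bis(tert-butyldimethylsilyloxy)-4-(3-methylbut-2-enyl)phenoxy]-2-methylbutanoate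
Product: 11 (2S,3R)-3-[3,5-bis(tert-butyldimethylsilyloxy)-4-(3-methylbut-2-enyl)phenoxy]-2-methylbutanoic acid, via trimethylsilyl ester 10 (not isolated)
Conditions: Me3SiOTf (2 equiv), 2,6-lutidine (3 equiv), CH2Cl2, 0 °C → rt; aq NaH2PO4
Reagents that add atoms: none
Why: Silyl triflate-mediated tert-butyl ester cleavage: O-silylation of the ester carbonyl and loss of isobutene by alkyl–oxygen fission give silyl ester 10, hydrolysed on work-up, so the acid is freed without hydroxide or heat and the aryl silyl ethers, the β-aryloxy unit and the α-stereocentre are left alone.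

Step 7
Reactants: 11 (2S,3R)-3-[3,5-bis(tert-butyldimethylsilyloxy)-4-(3-methylbut-2-enyl)phenoxy]-2-methylbutanoic acid
Product: 13 (2R,3S)-5,7-bis(tert-butyldimethylsilyloxy)-2,3-dimethyl-6-(3-methylbut-2-enyl)chroman-4-one, via acid chloride 12 (not isolated)
Conditions: 1-chloro-N,N,2-trimethylpropenylamine (1.1 equiv), CH2Cl2, 0 °C; then 2,6-di-tert-butyl-4-methylpyridine (1.5 equiv), SnCl4 (2.2 equiv), −78 °C; cold aq NaH2PO4/Na2HPO4 (pH 7)
Reagents that add atoms: none
Why: The chloroenamine turns acid 11 into acyl chloride 12 without base or free HCl, SnCl4 (in excess because the amide by-product also binds it) polarises 12 towards the acylium ion, the ring carbon ortho to the ether oxygen attacks it, and the arenium ion gives its proton to the hindered pyridine. This is the classical intramolecular Friedel–Crafts acylation of 3-aryloxypropanoyl chlorides to chroman-4-ones. The pyranone ring closes in a 6-exo mode at the acyl carbon (exo-trig for the complexed chloride, exo-dig for a free acylium ion), with the arene π bond endocyclic. No stereocentre is created, so the task is retention: C2 is never touched, and C3 is kept by excluding ketene formation (no amine able to deprotonate 12), enolisation of the product (−78 °C, cold neutral quench) and aryloxide elimination. Regioselectivity needs no control because rotation about the aryl–oxygen bond exchanges the two ortho carbons, so a single chromanone with prenyl at C6 and hydrogen at C8 should result. Chemoselectivity rests on the triply oxygen-activated ring reacting at −78 °C, on the silyl ethers blocking chroman formation, and on the proton trap keeping HCl/SnCl4 away from the prenyl alkene.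

Step 8
Reactants: 13 (2R,3S)-5,7-bis(tert-butyldimethylsilyloxy)-2,3-dimethyl-6-(3-methylbut-2-enyl)chroman-4-one
Product: 14 (2R,3S)-5,7-dihydroxy-2,3-dimethyl-6-(3-methylbut-2-enyl)chroman-4-one
Conditions: KHF2 (3 equiv), MeOH, rt
Reagents that add atoms: none
Why: Bifluoride cleavage of phenolic silyl ethers: the weakly acidic KHF2/MeOH medium removes both groups (the one peri to the ketone fastest) without generating a base strong enough to enolise C3 of the kinetically held cis-chromanone or to open the ring by retro-oxa-Michael reaction.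

Step 9
Reactants: 14 (2R,3S)-5,7-dihydroxy-2,3-dimethyl-6-(3-methylbut-2-enyl)chroman-4-one; 15 butanal
Product: 16 (2R,3S)-5,7-dihydroxy-2,3-dimethyl-6-(3-methylbut-2-enyl)-8-[1-(4-methylphenylsulfonyl)butyl]chroman-4-one (both epimers at the sulfonyl-bearing carbon)
Conditions: 15 (1.5 equiv), p-TolSO2H (1.5 equiv), MgSO4, CH2Cl2, rt
Reagents that add atoms: p-toluenesulfinic acid, Cc1ccc(cc1)S(=O)O
Why: Three-component sulfonylalkylation of an activated phenol (Mannich-type hydroxyalkylation followed by sulfinate capture of the benzylic position): C8 is the only unsubstituted ring carbon and is ortho and para to the two hydroxyl groups, the sulfinic acid is the sole and only moderately strong acid so the prenyl group should not cyclise at room temperature, and the new sulfonyl-bearing centre forms as a mixture that is erased in step 10.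

Step 10
Reactants: 16 (2R,3S)-5,7-dihydroxy-2,3-dimethyl-6-(3-methylbut-2-enyl)-8-[1-(4-methylphenylsulfonyl)butyl]chroman-4-one; 17 Meldrum's acid (2,2-dimethyl-1,3-dioxane-4,6-dione)
Product: 21 (2R,3S,10R)-5-hydroxy-2,3-dimethyl-6-(3-methylbut-2-enyl)-10-propyl-2,3,9,10-tetrahydro-4H,8H-pyrano[2,3-f]chromene-4,8-dione, via ortho-quinone methide 18 (not isolated), via Meldrum's acid adduct 19 (not isolated), via lactone acid 20 (not isolated)
Conditions: 17 (1.5 equiv), N-[3,5-bis(trifluoromethyl)phenyl]squaramide of 9-amino-9-deoxyepiquinidine or 9-amino-9-deoxyepiquinine (10 mol %, pseudo-enantiomer chosen for the R configuration at C1′ of 19), 5% aq NaHCO3, toluene, 0 °C → rt; aq NaH2PO4 wash; toluene, 105 °C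
Reagents that add atoms: none
Why: Bifunctional squaramide catalysis on an ortho-quinone methide made in situ from a 2-(1-sulfonylalkyl)phenol: bicarbonate deprotonates O7 and sulfinate leaves to give 18, the squaramide NH groups bind the C7 carbonyl while the protonated quinuclidine holds the Meldrum's acid enolate and delivers it to the Si face of C1′, which sets R under catalyst control, and heating the neutral adduct 19 lets O7 open the dioxanedione with loss of acetone (20) and then of CO2, while the weak biphasic base and the phenoxide character of the ring keep C3 from enolising.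

Step 11
Reactants: 21 (2R,3S,10R)-5-hydroxy-2,3-dimethyl-6-(3-methylbut-2-enyl)-10-propyl-2,3,9,10-tetrahydro-4H,8H-pyrano[2,3-f]chromene-4,8-dione
Product: 22 methyl (3R)-3-[(2R,3S)-5,7-dihydroxy-2,3-dimethyl-6-(3-methylbut-2-enyl)-4-oxochroman-8-yl]hexanoate (CNP0068017.1)
Conditions: MeOH, camphorsulfonic acid (10 mol %), rt; solid NaHCO3, filter, concentrate
Reagents that add atoms: methanol, CO
Why: Acid-catalysed methanolysis (transesterification) of an aryl lactone: the departing O7 phenol is para to the acyl-bearing C4a, hence a good leaving group and a poor nucleophile, so the open hydroxy ester is favoured in methanol, no stereocentre is touched, and the acid is neutralised before concentration to prevent re-closure.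

Compound list
1 | tert-butyl (S)-3-hydroxybutanoate | C[C@H](O)CC(=O)OC(C)(C)C | starting material
2 | dilithium alkoxide enolate of 1 (chelated, enolate oxygen cis to C3) | C[C@H]([O-])/C=C(\[O-])OC(C)(C)C.[Li+].[Li+] | intermediate
3 | tert-butyl (2S,3S)-3-hydroxy-2-methylbutanoate | C[C@H](O)[C@H](C)C(=O)OC(C)(C)C | intermediate
4 | phloroglucinol | Oc1cc(O)cc(O)c1 | starting material
5 | prenyl bromide | CC(C)=CCBr | starting material
6 | 2-(3-methylbut-2-enyl)benzene-1,3,5-triol | CC(C)=CCc1c(O)cc(O)cc1O | intermediate
7 | 1,3,5-tris(tert-butyldimethylsilyloxy)-2-(3-methylbut-2-enyl)benzene | CC(C)=CCc1c(O[Si](C)(C)C(C)(C)C)cc(O[Si](C)(C)C(C)(C)C)cc1O[Si](C)(C)C(C)(C)C | intermediate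
8 | 3,5-bis(tert-butyldimethylsilyloxy)-4-(3-methylbut-2-enyl)phenol | Oc1cc(O[Si](C)(C)C(C)(C)C)c(CC=C(C)C)c(O[Si](C)(C)C(C)(C)C)c1 | intermediate
9 | tert-butyl (2S,3R)-3-[3,5-bis(tert-butyldimethylsilyloxy)-4-(3-methylbut-2-enyl)phenoxy]-2-methylbutanoate | c1(O[C@H](C)[C@H](C)C(=O)OC(C)(C)C)cc(O[Si](C)(C)C(C)(C)C)c(CC=C(C)C)c(O[Si](C)(C)C(C)(C)C)c1 | intermediate
10 | trimethylsilyl (2S,3R)-3-[3,5-bis(tert-butyldimethylsilyloxy)-4-(3-methylbut-2-enyl)phenoxy]-2-methylbutanoate | c1(O[C@H](C)[C@H](C)C(=O)O[Si](C)(C)C)cc(O[Si](C)(C)C(C)(C)C)c(CC=C(C)C)c(O[Si](C)(C)C(C)(C)C)c1 | intermediate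
11 | (2S,3R)-3-[3,5-bis(tert-butyldimethylsilyloxy)-4-(3-methylbut-2-enyl)phenoxy]-2-methylbutanoic acid | c1(O[C@H](C)[C@H](C)C(=O)O)cc(O[Si](C)(C)C(C)(C)C)c(CC=C(C)C)c(O[Si](C)(C)C(C)(C)C)c1 | intermediate
12 | (2S,3R)-3-[3,5-bis(tert-butyldimethylsilyloxy)-4-(3-methylbut-2-enyl)phenoxy]-2-methylbutanoyl chloride | c1(O[C@H](C)[C@H](C)C(=O)Cl)cc(O[Si](C)(C)C(C)(C)C)c(CC=C(C)C)c(O[Si](C)(C)C(C)(C)C)c1 | intermediate
13 | (2R,3S)-5,7-bis(tert-butyldimethylsilyloxy)-2,3-dimethyl-6-(3-methylbut-2-enyl)chroman-4-one | c1c(O[Si](C)(C)C(C)(C)C)c(CC=C(C)C)c(O[Si](C)(C)C(C)(C)C)c2c1O[C@H](C)[C@H](C)C2=O | intermediate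
14 | (2R,3S)-5,7-dihydroxy-2,3-dimethyl-6-(3-methylbut-2-enyl)chroman-4-one | c1c(O)c(CC=C(C)C)c(O)c2c1O[C@H](C)[C@H](C)C2=O | intermediate
15 | butanal | CCCC=O | starting material
16 | (2R,3S)-5,7-dihydroxy-2,3-dimethyl-6-(3-methylbut-2-enyl)-8-[1-(4-methylphenylsulfonyl)butyl]chroman-4-one (epimers at the sulfonyl carbon) | CCCC(S(=O)(=O)c1ccc(C)cc1)c1c(O)c(CC=C(C)C)c(O)c2c1O[C@H](C)[C@H](C)C2=O | intermediate
17 | Meldrum's acid (2,2-dimethyl-1,3-dioxane-4,6-dione) | CC1(C)OC(=O)CC(=O)O1 | starting material
18 | (2R,3S)-8-butylidene-5-hydroxy-2,3-dimethyl-6-(3-methylbut-2-enyl)-2,3-dihydrochromene-4,7(8H)-dione (alkene geometry open) | CCCC=C1C(=O)C(CC=C(C)C)=C(O)C2=C1O[C@H](C)[C@H](C)C2=O | intermediate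
19 | 5-{(1R)-1-[(2R,3S)-5,7-dihydroxy-2,3-dimethyl-6-(3-methylbut-2-enyl)-4-oxochroman-8-yl]butyl}-2,2-dimethyl-1,3-dioxane-4,6-dione | CCC[C@H](C1C(=O)OC(C)(C)OC1=O)c1c(O)c(CC=C(C)C)c(O)c2c1O[C@H](C)[C@H](C)C2=O | intermediate
20 | (2R,3S,10R)-5-hydroxy-2,3-dimethyl-6-(3-methylbut-2-enyl)-4,8-dioxo-10-propyl-2,3,9,10-tetrahydro-4H,8H-pyrano[2,3-f]chromene-9-carboxylic acid (C9 undefined) | CCC[C@@H]1C(C(=O)O)C(=O)Oc2c(CC=C(C)C)c(O)c3c(c21)O[C@H](C)[C@H](C)C3=O | intermediate
21 | (2R,3S,10R)-5-hydroxy-2,3-dimethyl-6-(3-methylbut-2-enyl)-10-propyl-2,3,9,10-tetrahydro-4H,8H-pyrano[2,3-f]chromene-4,8-dione | CCC[C@@H]1CC(=O)Oc2c(CC=C(C)C)c(O)c3c(c21)O[C@H](C)[C@H](C)C3=O | intermediate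
22 | methyl (3R)-3-[(2R,3S)-5,7-dihydroxy-2,3-dimethyl-6-(3-methylbut-2-enyl)-4-oxochroman-8-yl]hexanoate | CCC[C@H](CC(=O)OC)c1c(O)c(CC=C(C)C)c(O)c2c1O[C@H](C)[C@H](C)C2=O | target

Total step count: 11. Longest linear sequence: 10 (steps 2–11, from phloroglucinol). Step 1 lies on the convergent branch.

Steps most likely to fail

**Step 7.** The prenyl double bond may be protonated. Lewis-acid desilylation may be followed by chroman closure. Configuration at C3 may be lost through ketene formation or aryloxide elimination. The fallback reverses the polarity of the arene and uses no acid. Acid 11 is coupled with MeNHOMe·HCl (EDC·HCl, N-methylmorpholine, CH2Cl2, 0 °C) to give the N-methoxy-N-methylamide F1. NBS (1.0 equiv, MeCN, −40 °C), for which the triply activated ring should outrun the alkene, brominates one of the two equivalent ortho carbons to give the aryl bromide F2. n-BuLi (THF, −90 °C) then triggers bromine–lithium exchange and Parham cyclisation of the aryllithium onto the amide. This forms the same C4–C4a bond and rejoins the route at 13.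

**Step 5.** The activated β-hydroxy ester may eliminate faster than the hindered secondary carbon is substituted. The fallback removes the acidifying carbonyl group before the displacement. Ester 3 is reduced with LiAlH4 (THF, 0 °C) to the diol F3. Its primary hydroxyl is silylated selectively (TBSCl 1.0 equiv, imidazole, CH2Cl2, 0 °C) to give the secondary alcohol F4. Mitsunobu reaction of F4 with phenol 8 (PPh3, DIAD, toluene) proceeds with the same inversion and gives the aryl ether F5. Camphorsulfonic acid in MeOH at 0 °C removes only the alkyl silyl ether, because aryl silyl ethers are the more acid-stable, and gives the primary alcohol F6. TEMPO (cat.)/PhI(OAc)2 in MeCN with aq NaH2PO4/Na2HPO4 oxidises F6 to the acid, rejoining the route at 11 and bypassing 9 and 10.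

**Step 10.** Facial selectivity may be poor on an alkyl-substituted quinone methide flanked by two oxygen-bearing carbons. The quinone methide may tautomerise to the styrene. Slow base-induced epimerisation at C3 is also possible. The fallback avoids the quinone methide and forms the C8–C1′ bond itself in the stereodefining event. Phenol 14 and commercial (E)-hex-2-enal react under iminium catalysis with (S)-2-[diphenyl(trimethylsilyloxy)methyl]pyrrolidine (20 mol %) and PhCO2H in toluene at 0 °C. This is a Friedel–Crafts conjugate addition followed by hemiacetal closure on O7. The shielding model for the E-iminium ion predicts R at the new centre and so the lactol F7. Oxidation with Ag2CO3 on Celite (toluene, 80 °C) gives the lactone, rejoining the route at 21 and bypassing 16.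

Further compounds
F1 | step 7 | (2S,3R)-3-[3,5-bis(tert-butyldimethylsilyloxy)-4-(3-methylbut-2-enyl)phenoxy]-N-methoxy-N,2-dimethylbutanamide | c1(O[C@H](C)[C@H](C)C(=O)N(C)OC)cc(O[Si](C)(C)C(C)(C)C)c(CC=C(C)C)c(O[Si](C)(C)C(C)(C)C)c1
F2 | step 7 | (2S,3R)-3-[2-bromo-3,5-bis(tert-butyldimethylsilyloxy)-4-(3-methylbut-2-enyl)phenoxy]-N-methoxy-N,2-dimethylbutanamide | c1(O[C@H](C)[C@H](C)C(=O)N(C)OC)c(Br)c(O[Si](C)(C)C(C)(C)C)c(CC=C(C)C)c(O[Si](C)(C)C(C)(C)C)c1
F3 | step 5 | (2R,3S)-2-methylbutane-1,3-diol | C[C@H](O)[C@H](C)CO
F4 | step 5 | (2S,3R)-4-(tert-butyldimethylsilyloxy)-3-methylbutan-2-ol | C[C@H](O)[C@H](C)CO[Si](C)(C)C(C)(C)C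
F5 | step 5 | tert-butyl{(2R,3R)-3-[3,5-bis(tert-butyldimethylsilyloxy)-4-(3-methylbut-2-enyl)phenoxy]-2-methylbutoxy}dimethylsilane | c1(O[C@H](C)[C@H](C)CO[Si](C)(C)C(C)(C)C)cc(O[Si](C)(C)C(C)(C)C)c(CC=C(C)C)c(O[Si](C)(C)C(C)(C)C)c1
F6 | step 5 | (2R,3R)-3-[3,5-bis(tert-butyldimethylsilyloxy)-4-(3-methylbut-2-enyl)phenoxy]-2-methylbutan-1-ol | c1(O[C@H](C)[C@H](C)CO)cc(O[Si](C)(C)C(C)(C)C)c(CC=C(C)C)c(O[Si](C)(C)C(C)(C)C)c1
F7 | step 10 | (2R,3S,10R)-5,8-dihydroxy-2,3-dimethyl-6-(3-methylbut-2-enyl)-10-propyl-2,3,9,10-tetrahydro-4H,8H-pyrano[2,3-f]chromen-4-one (anomers at C8) | CCC[C@@H]1CC(O)Oc2c(CC=C(C)C)c(O)c3c(c21)O[C@H](C)[C@H](C)C3=O
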